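**Retrosynthetic overview**
1. Target 23 ← hydrogenolysis of three aryl benzyl ethers; the side-chain CH2OH ← ozonolysis/reduction of a vinyl group.
2. anti Carbinol/methine pair of the side chain ← ruthenium-catalysed coupling of aryl propyne 16 (ring B) with benzylic alcohol 17 (ring C).
3. Propyne ← Sonogashira coupling on aryl iodide 14; the iodine is placed ortho to the free phenol of dihydroferulic acid at the outset.
4. Key disconnection: the bond between the two lactone methine carbons ← oxidative cross-coupling of two enolates (imide enolate of the ring B unit + ester enolate of the ring A unit), the auxiliary setting the centre next to the future CH2O.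
5. Only ring formed: the butyrolactone, closed directly after the coupling by imide reduction, lactonisation onto the ester and base equilibration to trans.

Assumption: the SMILES is read as (3R,4R) in the lactone and (1R,2R) in the side chain (aryl and hydroxyl anti); compounds 1, 5, 15 and 17 are taken as purchasable.

**Step 1**
Reactants: 1 3-(4-hydroxy-3-methoxyphenyl)propanoic acid (dihydroferulic acid)
Product: 2 3-(4-hydroxy-3-iodo-5-methoxyphenyl)propanoic acid
Conditions: N-iodosuccinimide (1.05 equiv), p-TsOH·H2O (10 mol %), MeCN, 0 °C to rt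
Reagents that add atoms: N-iodosuccinimide O=C1CCC(=O)N1I
Why: Electrophilic aromatic iodination, in which the free phenol directs to its only open ortho position (para is blocked), as in the iodination of vanillin.

**Step 2**
Reactants: 2 3-(4-hydroxy-3-iodo-5-methoxyphenyl)propanoic acid
Product: 4 3-[4-(benzyloxy)-3-iodo-5-methoxyphenyl]propanoic acid, via benzyl ester 3 (not isolated)
Conditions: BnBr (2.3 equiv), K2CO3, DMF, 50 °C; then 2 M NaOH, MeOH, 50 °C; HCl work-up
Reagents that add atoms: benzyl bromide BrCc1ccccc1; sodium hydroxide [Na+].[OH-] (oxygen of the regenerated CO2H)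
Why: Williamson etherification (the carboxylate is benzylated as well) followed by saponification of the benzyl ester in the same pot leaves only the aryl benzyl ether.

**Step 3**
Reactants: 4 3-[4-(benzyloxy)-3-iodo-5-methoxyphenyl]propanoic acid; 5 (S)-4-benzyl-1,3-oxazolidin-2-one
Product: 7 (4S)-4-benzyl-3-{3-[4-(benzyloxy)-3-iodo-5-methoxyphenyl]propanoyl}-1,3-oxazolidin-2-one, via mixed anhydride 6 (not isolated)
Conditions: t-BuCOCl, Et3N, THF, −20 °C; then 5, LiCl, −20 °C to rt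
Reagents that add atoms: pivaloyl chloride CC(C)(C)C(Cl)=O (its atoms stay only in 6)
Why: N-acylation of the Evans auxiliary through the mixed pivalic anhydride (LiCl/Et3N variant), the oxazolidinone attacking the less hindered acyl carbon.

**Step 4**
Reactants: 1 3-(4-hydroxy-3-methoxyphenyl)propanoic acid
Product: 8 benzyl 3-[4-(benzyloxy)-3-methoxyphenyl]propanoate
Conditions: BnBr (2.4 equiv), K2CO3, DMF, 60 °C
Reagents that add atoms: benzyl bromide BrCc1ccccc1
Why: One-pot double O-alkylation (Williamson ether formation plus carboxylate alkylation) gives the ring A ester partner with its phenol masked.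

**Step 5 (key step)**
Reactants: 7 (4S)-4-benzyl-3-{3-[4-(benzyloxy)-3-iodo-5-methoxyphenyl]propanoyl}-1,3-oxazolidin-2-one; 8 benzyl 3-[4-(benzyloxy)-3-methoxyphenyl]propanoate
Product: 11 benzyl (3R)-4-[(4S)-4-benzyl-2-oxo-1,3-oxazolidin-3-yl]-2-[4-(benzyloxy)-3-methoxybenzyl]-3-[4-(benzyloxy)-3-iodo-5-methoxybenzyl]-4-oxobutanoate (epimers at C2), via lithium imide enolate 9 (not isolated), via lithium ester enolate 10 (not isolated)
Conditions: 7 (1.0 equiv), 8 (1.5 equiv), LiN(i-Pr)2 (2.6 equiv), THF, −78 °C, 30 min; then Fe(acac)3 (2.6 equiv), −78 °C to rt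
Reagents that add atoms: lithium diisopropylamide CC(C)[N-]C(C)C.[Li+] (lithium stays only in 9 and 10)
Why: Oxidative enolate heterocoupling (Baran type), in which trivalent iron oxidises the chelated (Z)-imide enolate to an electrophilic α-carbonyl radical (an enolonium equivalent) that the ester enolate captures on the face away from the auxiliary benzyl group, so two α-carbons that are both nucleophilic as enolates are joined with the (R) centre next to the imide fixed, while the ester α-centre forms as a mixture that step 6 corrects.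

**Step 6**
Reactants: 11 benzyl (3R)-4-[(4S)-4-benzyl-2-oxo-1,3-oxazolidin-3-yl]-2-[4-(benzyloxy)-3-methoxybenzyl]-3-[4-(benzyloxy)-3-iodo-5-methoxybenzyl]-4-oxobutanoate
Product: 14 (3R,4R)-4-[4-(benzyloxy)-3-iodo-5-methoxybenzyl]-3-[4-(benzyloxy)-3-methoxybenzyl]oxolan-2-one, via hydroxy ester 12 (not isolated), via lactone epimer mixture 13 (not isolated)
Conditions: NaBH4 (4 equiv), THF/H2O (3:1), 0 °C to rt; extractive work-up; then DBU (0.5 equiv), toluene, 90 °C
Reagents that add atoms: none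
Why: Chemoselective borohydride reduction of the N-acyloxazolidinone (the benzyl ester is untouched) releases the auxiliary and a primary alcohol that lactonises onto the ester, and DBU epimerises the centre next to the lactone carbonyl to the thermodynamically favoured trans (3R,4R) isomer.

**Step 7**
Reactants: 14 (3R,4R)-4-[4-(benzyloxy)-3-iodo-5-methoxybenzyl]-3-[4-(benzyloxy)-3-methoxybenzyl]oxolan-2-one; 15 propyne
Product: 16 (3R,4R)-4-[4-(benzyloxy)-3-methoxy-5-(prop-1-yn-1-yl)benzyl]-3-[4-(benzyloxy)-3-methoxybenzyl]oxolan-2-one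
Conditions: propyne (ca. 1 M in THF, 4 equiv), PdCl2(PPh3)2 (5 mol %), CuI (10 mol %), Et3N, THF, rt to 50 °C, sealed tube
Reagents that add atoms: none
Why: Sonogashira coupling of the aryl iodide, where the benzylated phenol cannot cyclise to a benzofuran and the lactone tolerates the amine base.

**Step 8**
Reactants: 16 (3R,4R)-4-[4-(benzyloxy)-3-methoxy-5-(prop-1-yn-1-yl)benzyl]-3-[4-(benzyloxy)-3-methoxybenzyl]oxolan-2-one; 17 4-(benzyloxy)-3-methoxybenzyl alcohol
Product: 20 (3R,4R)-4-{4-(benzyloxy)-3-[(1R,2S)-1-[4-(benzyloxy)-3-methoxyphenyl]-1-hydroxybut-3-en-2-yl]-5-methoxybenzyl}-3-[4-(benzyloxy)-3-methoxybenzyl]oxolan-2-one, via aryl allene 18 (not isolated), via aldehyde 19 (not isolated)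
Conditions: 17 (3 equiv), RuH2(CO)(PPh3)3 (5 mol %), (R)-1-[(S)-2-(dicyclohexylphosphino)ferrocenyl]ethyl-di-tert-butylphosphine or its enantiomer (5 mol %), Bu4NI (10 mol %), THF, 100 °C, sealed tube
Reagents that add atoms: none
Why: Ruthenium-catalysed redox-neutral alkyne–alcohol coupling (Krische anti-(α-aryl)allylation of 1-arylpropynes), in which the ruthenium hydride formed by dehydrogenating 17 isomerises the propyne to allene 18 and hydrometalates it to an (E)-cinnamyl-type ruthenium species that adds to aldehyde 19 through a closed chair transition state to give the anti pair, the ligand antipode that delivers the (1R,2S) product being the one used.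

**Step 9**
Reactants: 20 (3R,4R)-4-{4-(benzyloxy)-3-[(1R,2S)-1-[4-(benzyloxy)-3-methoxyphenyl]-1-hydroxybut-3-en-2-yl]-5-methoxybenzyl}-3-[4-(benzyloxy)-3-methoxybenzyl]oxolan-2-one
Product: 22 (3R,4R)-4-{4-(benzyloxy)-3-[(1R,2R)-1-[4-(benzyloxy)-3-methoxyphenyl]-1,3-dihydroxypropan-2-yl]-5-methoxybenzyl}-3-[4-(benzyloxy)-3-methoxybenzyl]oxolan-2-one, via hydroxy aldehyde 21 (not isolated)
Conditions: O3, CH2Cl2/MeOH (3:1), −78 °C, Sudan Red 7B end point; then NaBH4 (5 equiv), −78 to 0 °C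
Reagents that add atoms: ozone [O-][O+]=O
Why: Ozonolysis of the only C=C bond (much faster than attack on the alkoxyarenes) with borohydride reduction in the same flask turns the vinyl group into CH2OH before the epimerisable α-aryl aldehyde can equilibrate, so both side-chain centres are retained.

**Step 10**
Reactants: 22 (3R,4R)-4-{4-(benzyloxy)-3-[(1R,2R)-1-[4-(benzyloxy)-3-methoxyphenyl]-1,3-dihydroxypropan-2-yl]-5-methoxybenzyl}-3-[4-(benzyloxy)-3-methoxybenzyl]oxolan-2-one
Product: 23 (3R,4R)-4-{3-[(1R,2R)-1,3-dihydroxy-1-(4-hydroxy-3-methoxyphenyl)propan-2-yl]-4-hydroxy-5-methoxybenzyl}-3-(4-hydroxy-3-methoxybenzyl)oxolan-2-one (CNP0109231.2)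
Conditions: H2 (1 atm), 10 % Pd/C, EtOAc/EtOH, rt, stopped at full debenzylation
Reagents that add atoms: none
Why: Catalytic hydrogenolysis removes the three aryl benzyl ethers, which cleave much faster than the secondary benzylic alcohol under neutral conditions, as in the closing step of lignin model syntheses.

**Compound list**
1 | 3-(4-hydroxy-3-methoxyphenyl)propanoic acid | COc1cc(CCC(=O)O)ccc1O | starting material
2 | 3-(4-hydroxy-3-iodo-5-methoxyphenyl)propanoic acid | COc1cc(CCC(=O)O)cc(I)c1O | intermediate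
3 | benzyl 3-[4-(benzyloxy)-3-iodo-5-methoxyphenyl]propanoate (not isolated) | COc1cc(CCC(=O)OCc2ccccc2)cc(I)c1OCc1ccccc1 | intermediate
4 | 3-[4-(benzyloxy)-3-iodo-5-methoxyphenyl]propanoic acid | COc1cc(CCC(=O)O)cc(I)c1OCc1ccccc1 | intermediate
5 | (S)-4-benzyl-1,3-oxazolidin-2-one | O=C1N[C@@H](Cc2ccccc2)CO1 | starting material
6 | 3-[4-(benzyloxy)-3-iodo-5-methoxyphenyl]propanoic pivalic anhydride (not isolated) | COc1cc(CCC(=O)OC(=O)C(C)(C)C)cc(I)c1OCc1ccccc1 | intermediate
7 | (4S)-4-benzyl-3-{3-[4-(benzyloxy)-3-iodo-5-methoxyphenyl]propanoyl}-1,3-oxazolidin-2-one | COc1cc(CCC(=O)N2[C@@H](Cc3ccccc3)COC2=O)cc(I)c1OCc1ccccc1 | intermediate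
8 | benzyl 3-[4-(benzyloxy)-3-methoxyphenyl]propanoate | COc1cc(CCC(=O)OCc2ccccc2)ccc1OCc1ccccc1 | intermediate
9 | lithium (Z)-enolate of imide 7 (not isolated) | [Li+].[O-]/C(=C\Cc1cc(OC)c(OCc2ccccc2)c(I)c1)N1[C@@H](Cc2ccccc2)COC1=O | intermediate
10 | lithium enolate of ester 8 (not isolated) | [Li+].[O-]C(OCc1ccccc1)=CCc1ccc(OCc2ccccc2)c(OC)c1 | intermediate
11 | benzyl (3R)-4-[(4S)-4-benzyl-2-oxo-1,3-oxazolidin-3-yl]-2-[4-(benzyloxy)-3-methoxybenzyl]-3-[4-(benzyloxy)-3-iodo-5-methoxybenzyl]-4-oxobutanoate, epimers at C2 | COc1cc(C[C@H](C(Cc2ccc(OCc3ccccc3)c(OC)c2)C(=O)OCc2ccccc2)C(=O)N2[C@@H](Cc3ccccc3)COC2=O)cc(I)c1OCc1ccccc1 | intermediate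
12 | benzyl (3R)-2-[4-(benzyloxy)-3-methoxybenzyl]-3-[4-(benzyloxy)-3-iodo-5-methoxybenzyl]-4-hydroxybutanoate, epimers at C2 (not isolated) | COc1cc(C[C@@H](CO)C(Cc2ccc(OCc3ccccc3)c(OC)c2)C(=O)OCc2ccccc2)cc(I)c1OCc1ccccc1 | intermediate
13 | (4R)-4-[4-(benzyloxy)-3-iodo-5-methoxybenzyl]-3-[4-(benzyloxy)-3-methoxybenzyl]oxolan-2-one, cis/trans mixture at C3 (not isolated) | COc1cc(CC2C(=O)OC[C@@H]2Cc2cc(OC)c(OCc3ccccc3)c(I)c2)ccc1OCc1ccccc1 | intermediate
14 | (3R,4R)-4-[4-(benzyloxy)-3-iodo-5-methoxybenzyl]-3-[4-(benzyloxy)-3-methoxybenzyl]oxolan-2-one | COc1cc(C[C@H]2C(=O)OC[C@@H]2Cc2cc(OC)c(OCc3ccccc3)c(I)c2)ccc1OCc1ccccc1 | intermediate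
15 | propyne | CC#C | starting material
16 | (3R,4R)-4-[4-(benzyloxy)-3-methoxy-5-(prop-1-yn-1-yl)benzyl]-3-[4-(benzyloxy)-3-methoxybenzyl]oxolan-2-one | COc1cc(C[C@H]2C(=O)OC[C@@H]2Cc2cc(OC)c(OCc3ccccc3)c(C#CC)c2)ccc1OCc1ccccc1 | intermediate
17 | 4-(benzyloxy)-3-methoxybenzyl alcohol | COc1cc(CO)ccc1OCc1ccccc1 | starting material
18 | (3R,4R)-4-[4-(benzyloxy)-3-methoxy-5-(propa-1,2-dien-1-yl)benzyl]-3-[4-(benzyloxy)-3-methoxybenzyl]oxolan-2-one (not isolated) | COc1cc(C[C@H]2C(=O)OC[C@@H]2Cc2cc(OC)c(OCc3ccccc3)c(C=C=C)c2)ccc1OCc1ccccc1 | intermediate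
19 | 4-(benzyloxy)-3-methoxybenzaldehyde (not isolated) | COc1cc(C=O)ccc1OCc1ccccc1 | intermediate
20 | (3R,4R)-4-{4-(benzyloxy)-3-[(1R,2S)-1-[4-(benzyloxy)-3-methoxyphenyl]-1-hydroxybut-3-en-2-yl]-5-methoxybenzyl}-3-[4-(benzyloxy)-3-methoxybenzyl]oxolan-2-one | COc1cc(C[C@H]2C(=O)OC[C@@H]2Cc2cc(OC)c(OCc3ccccc3)c([C@H](C=C)[C@@H](O)c3ccc(OCc4ccccc4)c(OC)c3)c2)ccc1OCc1ccccc1 | intermediate
21 | (3R,4R)-4-{4-(benzyloxy)-3-[(1R,2S)-1-[4-(benzyloxy)-3-methoxyphenyl]-1-hydroxy-3-oxopropan-2-yl]-5-methoxybenzyl}-3-[4-(benzyloxy)-3-methoxybenzyl]oxolan-2-one (not isolated) | COc1cc(C[C@H]2C(=O)OC[C@@H]2Cc2cc(OC)c(OCc3ccccc3)c([C@H](C=O)[C@@H](O)c3ccc(OCc4ccccc4)c(OC)c3)c2)ccc1OCc1ccccc1 | intermediate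
22 | (3R,4R)-4-{4-(benzyloxy)-3-[(1R,2R)-1-[4-(benzyloxy)-3-methoxyphenyl]-1,3-dihydroxypropan-2-yl]-5-methoxybenzyl}-3-[4-(benzyloxy)-3-methoxybenzyl]oxolan-2-one | COc1cc(C[C@H]2C(=O)OC[C@@H]2Cc2cc(OC)c(OCc3ccccc3)c([C@H](CO)[C@@H](O)c3ccc(OCc4ccccc4)c(OC)c3)c2)ccc1OCc1ccccc1 | intermediate
23 | (3R,4R)-4-{3-[(1R,2R)-1,3-dihydroxy-1-(4-hydroxy-3-methoxyphenyl)propan-2-yl]-4-hydroxy-5-methoxybenzyl}-3-(4-hydroxy-3-methoxybenzyl)oxolan-2-one | COc1cc(C[C@H]2C(=O)OC[C@@H]2Cc2cc(OC)c(O)c([C@H](CO)[C@@H](O)c3ccc(O)c(OC)c3)c2)ccc1O | target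

**Totals**
Total step count: 10. Longest linear sequence: 9 (steps 1, 2, 3, 5, 6, 7, 8, 9, 10; step 4 is the side branch).

**Three steps most likely to fail, each with a fallback**

Step 5 (oxidative enolate heterocoupling). Homodimers of either enolate, a modest yield and imperfect face control at the imide α-carbon are the dangers. The fallback sets out from 7 and comes back at 14. It keeps the same polarity logic but uses a two-electron enolonium equivalent. The sodium enolate of 7 (NaN(SiMe3)2, THF, −78 °C) is alkylated with tert-butyl bromoacetate to give the alkylated imide F1. NaBH4 in THF/H2O then gives the hydroxy tert-butyl ester F2, and TFA in CH2Cl2 closes it to the monobenzyl lactone F3. Deprotonation with LiN(SiMe3)2 (THF, −78 °C) and alkylation trans to the existing substituent with 4-(benzyloxy)-3-methoxybenzyl bromide F4 (from 17 and PBr3) delivers 14.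

Step 8 (ruthenium-catalysed alkyne–alcohol coupling). The ortho-benzyloxy group crowds the forming centre, the alkyne may simply be transfer-hydrogenated, and the enantioselectivity is untested on this substrate. The fallback sets out from 14 and comes back at 20. A Heck reaction of 14 with allyl acetate (Pd(OAc)2, Ag2CO3, toluene, 90 °C) gives the (E)-cinnamyl acetate F5. Palladium-catalysed borylation (bis(pinacolato)diboron, tris(dibenzylideneacetone)dipalladium, DMSO, 50 °C) gives the (E)-allyl pinacol boronate F6. Allylboration of purchased aldehyde 19 under (R)-TRIP phosphoric acid catalysis (toluene, −30 °C) through the usual chair transition state then gives the anti alcohol 20.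

Step 9 (ozonolysis/borohydride). Ozone may attack the three alkoxyarene rings, hydroxy aldehyde 21 may epimerise or undergo retro-aldol cleavage, and borohydride may touch the lactone. The fallback sets out from 20 and comes back at 22. It replaces ozone by osmylation and glycol cleavage through an isolated intermediate. Dihydroxylation (OsO4 2 mol %, N-methylmorpholine N-oxide, acetone/H2O) gives the triol F7. NaIO4 in THF/pH 7 buffer at 0 °C then cleaves the terminal glycol, and NaBH4 is added at once to reduce aldehyde 21 to 22.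

**Further compounds**
F1 | step 5 | tert-butyl (3R)-4-[(4S)-4-benzyl-2-oxo-1,3-oxazolidin-3-yl]-3-[4-(benzyloxy)-3-iodo-5-methoxybenzyl]-4-oxobutanoate | COc1cc(C[C@H](CC(=O)OC(C)(C)C)C(=O)N2[C@@H](Cc3ccccc3)COC2=O)cc(I)c1OCc1ccccc1
F2 | step 5 | tert-butyl (3R)-3-[4-(benzyloxy)-3-iodo-5-methoxybenzyl]-4-hydroxybutanoate | COc1cc(C[C@@H](CO)CC(=O)OC(C)(C)C)cc(I)c1OCc1ccccc1
F3 | step 5 | (4R)-4-[4-(benzyloxy)-3-iodo-5-methoxybenzyl]oxolan-2-one | COc1cc(C[C@H]2COC(=O)C2)cc(I)c1OCc1ccccc1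
F4 | step 5 | 4-(benzyloxy)-3-methoxybenzyl bromide | COc1cc(CBr)ccc1OCc1ccccc1
F5 | step 8 | (3R,4R)-4-{3-[(E)-3-acetoxyprop-1-en-1-yl]-4-(benzyloxy)-5-methoxybenzyl}-3-[4-(benzyloxy)-3-methoxybenzyl]oxolan-2-one | COc1cc(C[C@H]2C(=O)OC[C@@H]2Cc2cc(OC)c(OCc3ccccc3)c(/C=C/COC(C)=O)c2)ccc1OCc1ccccc1
F6 | step 8 | (3R,4R)-4-{4-(benzyloxy)-3-methoxy-5-[(E)-3-(4,4,5,5-tetramethyl-1,3,2-dioxaborolan-2-yl)prop-1-en-1-yl]benzyl}-3-[4-(benzyloxy)-3-methoxybenzyl]oxolan-2-one | COc1cc(C[C@H]2C(=O)OC[C@@H]2Cc2cc(OC)c(OCc3ccccc3)c(/C=C/CB3OC(C)(C)C(C)(C)O3)c2)ccc1OCc1ccccc1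
F7 | step 9 | (3R,4R)-4-{4-(benzyloxy)-3-[(1R,2S)-1-[4-(benzyloxy)-3-methoxyphenyl]-1,3,4-trihydroxybutan-2-yl]-5-methoxybenzyl}-3-[4-(benzyloxy)-3-methoxybenzyl]oxolan-2-one, epimers at the new carbinol carbon | COc1cc(C[C@H]2C(=O)OC[C@@H]2Cc2cc(OC)c(OCc3ccccc3)c([C@H](C(O)CO)[C@@H](O)c3ccc(OCc4ccccc4)c(OC)c3)c2)ccc1OCc1ccccc1
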